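Ring A is disconnected at C3–C4. The chain C3(=O)–C4–C5–C6(=O) is a 1,4-dicarbonyl that joins the ring A ketone to the ring B ketone through the quaternary C4. A carbene-catalysed intramolecular Stetter reaction of a C3 aldehyde with a C5=C4 alkylidene enone therefore closes ring A and creates C4 in one operation. The precursor is a ring B 2-silyloxy enone that already holds the C9 quaternary centre and the whole side chain. It carries an E-configured C5=C4(CH3)(CH2OAc) alkylidene and a three-carbon aldehyde arm on C10, cis to the side chain. The C10 centre and the alkene geometry together relay the C4 configuration.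

Key step: step 15

Numbering used throughout: ring A = C1, C2, C3, C4, C5, C10; ring B = C5, C6, C7, C8, C9, C10; side chain C11–C15 on C9 with methyl C16 on C13; methyls C17 on C8, C18 on C4, C20 on C9; C19 is the CH2O carbon on C4.

Assumption: stereocentres that are erased later (C8 in 14, C7 and C8 in 16, C5 in 20 and 25) do not matter; they are left open in the SMILES or drawn as the expected epimer. Compounds 1, 4, 7 and 19 are taken as purchasable.

Step 1
Reactants: 1 (2E)-3-methylpent-2-en-4-yn-1-ol
Product: 2 triisopropyl{[(2E)-3-methylpent-2-en-4-yn-1-yl]oxy}silane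
Conditions: i-Pr3SiCl, imidazole, DMF, 0 °C → rt
Reagents that add atoms: chlorotriisopropylsilane, CC(C)[Si](Cl)(C(C)C)C(C)C
Why: Standard silyl ether formation at the primary allylic alcohol; the triisopropylsilyl group is chosen because it should survive the later organometallics, hot hydroxide, mild acid and the quinone oxidation.

Step 2
Reactants: 2 triisopropyl{[(2E)-3-methylpent-2-en-4-yn-1-yl]oxy}silane
Product: 3 triisopropyl{[(2E)-3-methylpenta-2,4-dien-1-yl]oxy}silane
Conditions: H2 (1 atm), Pd/CaCO3 poisoned with Pb(OAc)2, quinoline, hexane, rt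
Reagents that add atoms: none
Why: Lindlar-type semihydrogenation of the terminal alkyne should stop at the vinyl group and leave the E trisubstituted alkene (the later C13=C14) untouched.

Step 3
Reactants: 3 triisopropyl{[(2E)-3-methylpenta-2,4-dien-1-yl]oxy}silane; 4 2-iodocyclohex-2-en-1-one
Product: 6 2-[(3E)-3-methyl-5-(triisopropylsilyloxy)pent-3-en-1-yl]cyclohex-2-en-1-one, via B-alkyl-9-BBN borane 5 (not isolated)
Conditions: 9-BBN-H, THF, 0 °C → rt; then 4, PdCl2(dppf) (cat.), AsPh3, Cs2CO3, DMF/H2O, rt
Reagents that add atoms: none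
Why: 9-BBN should hydroborate only the monosubstituted terminal alkene of the diene with boron on the terminal carbon (C11), and B-alkyl Suzuki–Miyaura coupling with an α-iodoenone is an established route to 2-alkylcyclohexenones, so the complete side chain is attached to C9 in one operation.

Step 4
Reactants: 6 2-[(3E)-3-methyl-5-(triisopropylsilyloxy)pent-3-en-1-yl]cyclohex-2-en-1-one; 7 2-(2-bromoethyl)-1,3-dioxolane
Product: 10 (2S,3R)-3-[2-(1,3-dioxolan-2-yl)ethyl]-2-methyl-2-[(3E)-3-methyl-5-(triisopropylsilyloxy)pent-3-en-1-yl]cyclohexan-1-one, via Grignard reagent 8 (not isolated), via magnesium enolate 9 (not isolated)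
Conditions: 7, Mg, THF; then 6, Cu(OTf)2 (cat.), chiral imidazolinium salt (NHC precursor, cat.), Et2O, −30 °C; then MeI, DMPU, −30 °C → rt
Reagents that add atoms: iodomethane, CI
Why: Copper-catalysed asymmetric conjugate addition of a Grignard reagent to a 2-substituted cyclohexenone sets C10 under ligand control (ligand antipode chosen for 10R), and alkylation of the magnesium enolate with iodomethane occurs anti to the new C10 arm, so C9 is set with its methyl trans to the arm and the arm cis to the side chain.

Step 5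
Reactants: 10 ketone with C9 and C10 set
Product: 13 C6=C7 enone (C8 ketone; C9 and C10 as in 10), via lithium enolate 11 (not isolated), via silyl enol ether 12 (not isolated)
Conditions: LiN(i-Pr)2, THF, −78 °C; Me3SiCl; then Pd(OAc)2, MeCN, rt
Reagents that add atoms: none
Why: Saegusa–Ito oxidation; only C7 carries enolisable hydrogen because C9 is quaternary, so the silyl enol ether and hence the C6=C7 double bond should form regiospecifically.

Step 6
Reactants: 13 C6=C7 enone
Product: 14 tertiary allylic alcohol (C8 carbinol bearing methyl C17; C8 epimers)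
Conditions: MeLi, Et2O, −78 °C; then H2O
Reagents that add atoms: methyllithium, [Li]C
Why: 1,2-Addition of methyllithium to the enone carbonyl introduces C17; the configuration of the new carbinol centre is irrelevant because it is erased in step 7.

Step 7
Reactants: 14 tertiary allylic alcohol
Product: 15 ring B enone C6(=O)–C7=C8(CH3) with C9 (methyl, side chain) and C10 (dioxolanylethyl arm)
Conditions: pyridinium chlorochromate, NaOAc, 4 Å MS, CH2Cl2, rt
Reagents that add atoms: none
Why: Babler–Dauben oxidative 1,3-transposition of a tertiary allylic alcohol moves the oxygen from C8 to C6 and delivers the β-methyl enone; the acetate buffer should protect the dioxolane.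

Step 8
Reactants: 15 ring B enone
Product: 16 C7,C8-epoxy ketone
Conditions: H2O2 (30 %), NaOH, MeOH, 0 °C → rt
Reagents that add atoms: hydrogen peroxide, OO
Why: Weitz–Scheffer nucleophilic epoxidation should attack only the electron-poor enone double bond and leave the side-chain alkene alone; either epoxide face serves because both centres become sp2 in step 9.

Step 9
Reactants: 16 C7,C8-epoxy ketone
Product: 17 diosphenol C6(=O)–C7(OH)=C8(CH3)
Conditions: KOH, t-BuOH/H2O, 70 °C
Reagents that add atoms: none
Why: Base-mediated isomerisation of an α,β-epoxy ketone to a diosphenol (hydroxide opens the epoxide at C7 and the β-hydroxy ketone dehydrates) installs the C7 oxygen without acid, which the dioxolane would not tolerate.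

Step 10
Reactants: 17 diosphenol
Product: 18 C7 O-triisopropylsilyl diosphenol ether
Conditions: i-Pr3SiCl, imidazole, DMAP (cat.), DMF, rt
Reagents that add atoms: chlorotriisopropylsilane, CC(C)[Si](Cl)(C(C)C)C(C)C
Why: O-Silylation of the acidic enol; the silyloxy group also makes C8 a poor conjugate acceptor and shields the C6 oxygen, which matters in steps 12 and 15.

Step 11
Reactants: 18 C7 O-silyl diosphenol ether; 19 2-chloro-2-oxoethyl acetate (acetoxyacetyl chloride)
Product: 20 C5-(acetoxyacetyl) 1,3-diketone
Conditions: 19, MgBr2·OEt2, i-Pr2NEt, CH2Cl2, 0 °C → rt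
Reagents that add atoms: none
Why: Magnesium-promoted soft enolisation and C-acylation by the acid chloride (crossed Claisen-type acylation) should functionalise C5, the only α-carbon of the C6 ketone that bears hydrogen, and brings in C4 and C19 with the acetate already in place while no strong base meets the ester.

Step 12
Reactants: 20 C5-(acetoxyacetyl) 1,3-diketone
Product: 22 (Z)-enol triflate C5=C4(OTf)(CH2OAc), via lithium enolate 21 (not isolated)
Conditions: LiN(SiMe3)2, Et2O, −78 °C; then Tf2O, −78 °C
Reagents that add atoms: trifluoromethanesulfonic anhydride, O=S(=O)(OS(=O)(=O)C(F)(F)F)C(F)(F)F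
Why: Enol triflate formation from the lithium chelate of a 1,3-diketone: chelation holds the exocyclic oxygen cis to C6=O (Z geometry), and the bulky silyloxy group on C7 next to the C6 oxygen should steer sulfonylation to the exocyclic oxygen.

Step 13
Reactants: 22 (Z)-enol triflate
Product: 23 (E)-alkylidene enone C5=C4(CH3)(CH2OAc) with the dioxolane arm
Conditions: MeZnCl, Pd(PPh3)4 (cat.), THF, 0 °C → rt
Reagents that add atoms: methylzinc chloride, C[Zn]Cl
Why: Negishi cross-coupling of the vinylogous acyl triflate proceeds with retention of alkene geometry, so methyl C18 ends cis to C6=O and the acetoxymethyl group cis to C10, an arrangement in which the C19 oxygen cannot cyclise onto C6.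

Step 14
Reactants: 23 (E)-alkylidene enone acetal
Product: 24 C3 aldehyde (ring B 2-silyloxy enone with E alkylidene, C10 propanal arm cis to the side chain)
Conditions: PPTS (cat.), acetone/H2O (9:1), 50 °C
Reagents that add atoms: water, O
Why: Mild acid-catalysed acetal hydrolysis frees the aldehyde; both triisopropylsilyl ethers, the acetate and the alkene geometry should survive these conditions.

Step 15
Reactants: 24 C3 aldehyde
Product: 25 trans-fused bicyclic 3,6-diketone with quaternary C4 (S), C5–H and C10–H
Conditions: aminoindanol-derived N-pentafluorophenyl triazolium tetrafluoroborate (20 mol %), KN(SiMe3)2 (18 mol %), toluene, 23 → 40 °C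
Reagents that add atoms: none
Why: Proposed new method: the carbene adds to the C3 aldehyde to give the Breslow intermediate, whose nucleophilic C3 adds to C4 of the C6-conjugated alkylidene, and proton transfer to C5 of the C6 enolate with loss of the carbene releases the 1,4-diketone; the closest known reaction type is the enantioselective intramolecular Stetter reaction that forms quaternary centres from β,β-disubstituted acceptors, which has not been shown for a fully substituted acceptor closing a carbocycle. Ring A closes in the 6-endo-trig mode, because both C4 and C5 of the reacting double bond lie inside the new ring. C4 is controlled by the substrate: allylic 1,3-strain with the acetoxymethyl group on C4 forces the C10 arm axial, so C3 can reach only the C4 face on the side of the arm, and with the E geometry this gives the (S) configuration, the catalyst antipode being chosen to match this approach. C5 is set by protonation and is erased in step 16. The step needs attack at C4 in preference to C8 and to the C6 carbonyl: the C7 silyloxy group and the adjacent quaternary C9 deactivate C8, and benzoin-type addition to C6 is reversible whereas the conjugate addition is not.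

Step 16
Reactants: 25 bicyclic 3,6-diketone
Product: 26 C5=C10 dienone (bis-silyl ether of the target)
Conditions: DDQ, 1,4-dioxane, 90 °C
Reagents that add atoms: none
Why: Quinone dehydrogenation of an enone to a cross-conjugated dienone (the reaction that converts steroidal 4-en-3-ones into 1,4-dien-3-ones in the presence of saturated ketones): the conjugated C6 ketone enolises toward C5 and loses hydride from C10, while the isolated C3 ketone should not react.

Step 17
Reactants: 26 C5=C10 dienone bis-silyl ether
Product: 27 target, (4S,9S) in the numbering used here with the (13E) side chain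
Conditions: HF·pyridine, pyridine/THF, 0 °C → rt
Reagents that add atoms: none
Why: Fluoride-mediated desilylation should remove both the enol silyl ether at C7 and the primary silyl ether at C15 under buffered conditions that leave the C19 acetate untouched; no stereocentre is affected.

Compound list
1 | (2E)-3-methylpent-2-en-4-yn-1-ol | C#C/C(C)=C/CO | starting material
2 | triisopropyl{[(2E)-3-methylpent-2-en-4-yn-1-yl]oxy}silane | C#C/C(C)=C/CO[Si](C(C)C)(C(C)C)C(C)C | intermediate
3 | triisopropyl{[(2E)-3-methylpenta-2,4-dien-1-yl]oxy}silane | C=C/C(C)=C/CO[Si](C(C)C)(C(C)C)C(C)C | intermediate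
4 | 2-iodocyclohex-2-en-1-one | O=C1CCCC=C1I | starting material
5 | 9-[(3E)-3-methyl-5-(triisopropylsilyloxy)pent-3-en-1-yl]-9-borabicyclo[3.3.1]nonane | CC(C)[Si](OC/C=C(C)/CCB1C2CCCC1CCC2)(C(C)C)C(C)C | intermediate (not isolated)
6 | 2-[(3E)-3-methyl-5-(triisopropylsilyloxy)pent-3-en-1-yl]cyclohex-2-en-1-one | O=C1CCCC=C1CC/C(C)=C/CO[Si](C(C)C)(C(C)C)C(C)C | intermediate
7 | 2-(2-bromoethyl)-1,3-dioxolane | BrCCC1OCCO1 | starting material
8 | [2-(1,3-dioxolan-2-yl)ethyl]magnesium bromide | Br[Mg]CCC1OCCO1 | intermediate (not isolated)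
9 | bromomagnesium enolate from the conjugate addition (C8–OMgBr, C8=C9, arm on C10) | Br[Mg]OC1=C(CC/C(C)=C/CO[Si](C(C)C)(C(C)C)C(C)C)[C@@H](CCC2OCCO2)CCC1 | intermediate (not isolated)
10 | (2S,3R)-3-[2-(1,3-dioxolan-2-yl)ethyl]-2-methyl-2-[(3E)-3-methyl-5-(triisopropylsilyloxy)pent-3-en-1-yl]cyclohexan-1-one (arm cis to side chain) | O=C1CCC[C@H](CCC2OCCO2)[C@]1(C)CC/C(C)=C/CO[Si](C(C)C)(C(C)C)C(C)C | intermediate
11 | lithium enolate of 10 (C7=C8–OLi) | [Li]OC1=CCC[C@H](CCC2OCCO2)[C@]1(C)CC/C(C)=C/CO[Si](C(C)C)(C(C)C)C(C)C | intermediate (not isolated)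
12 | trimethylsilyl enol ether of 10 (C7=C8–OSiMe3) | C[Si](C)(C)OC1=CCC[C@H](CCC2OCCO2)[C@]1(C)CC/C(C)=C/CO[Si](C(C)C)(C(C)C)C(C)C | intermediate (not isolated)
13 | 5-[2-(1,3-dioxolan-2-yl)ethyl]-6-methyl-6-[(3E)-3-methyl-5-(triisopropylsilyloxy)pent-3-en-1-yl]cyclohex-2-en-1-one, C9 and C10 as in 10 | O=C1C=CC[C@H](CCC2OCCO2)[C@]1(C)CC/C(C)=C/CO[Si](C(C)C)(C(C)C)C(C)C | intermediate
14 | 5-[2-(1,3-dioxolan-2-yl)ethyl]-1,6-dimethyl-6-[(3E)-3-methyl-5-(triisopropylsilyloxy)pent-3-en-1-yl]cyclohex-2-en-1-ol, C8 epimers, C9 and C10 as in 10 | CC1(O)C=CC[C@H](CCC2OCCO2)[C@]1(C)CC/C(C)=C/CO[Si](C(C)C)(C(C)C)C(C)C | intermediate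
15 | 5-[2-(1,3-dioxolan-2-yl)ethyl]-3,4-dimethyl-4-[(3E)-3-methyl-5-(triisopropylsilyloxy)pent-3-en-1-yl]cyclohex-2-en-1-one, C9 and C10 as in 10 | O=C1C=C(C)[C@@](C)(CC/C(C)=C/CO[Si](C(C)C)(C(C)C)C(C)C)[C@@H](CCC2OCCO2)C1 | intermediate
16 | 2,3-epoxide of 15 (C7,C8-epoxy ketone, epoxide configuration open) | O=C1C2OC2(C)[C@@](C)(CC/C(C)=C/CO[Si](C(C)C)(C(C)C)C(C)C)[C@@H](CCC3OCCO3)C1 | intermediate
17 | 2-hydroxy derivative of 15 (diosphenol, C7–OH) | O=C1C(O)=C(C)[C@@](C)(CC/C(C)=C/CO[Si](C(C)C)(C(C)C)C(C)C)[C@@H](CCC2OCCO2)C1 | intermediate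
18 | 2-(triisopropylsilyloxy) derivative of 15 (C7–OSi(i-Pr)3) | O=C1C(O[Si](C(C)C)(C(C)C)C(C)C)=C(C)[C@@](C)(CC/C(C)=C/CO[Si](C(C)C)(C(C)C)C(C)C)[C@@H](CCC2OCCO2)C1 | intermediate
19 | 2-chloro-2-oxoethyl acetate (acetoxyacetyl chloride) | CC(=O)OCC(Cl)=O | starting material
20 | 18 bearing an acetoxyacetyl group on C5 (1,3-diketone, C5 enolisable) | O=C1C(O[Si](C(C)C)(C(C)C)C(C)C)=C(C)[C@@](C)(CC/C(C)=C/CO[Si](C(C)C)(C(C)C)C(C)C)[C@@H](CCC2OCCO2)C1C(=O)COC(C)=O | intermediate
21 | lithium enolate (chelate) of 20, exocyclic O–Li cis to C6=O | O=C1C(O[Si](C(C)C)(C(C)C)C(C)C)=C(C)[C@@](C)(CC/C(C)=C/CO[Si](C(C)C)(C(C)C)C(C)C)[C@@H](CCC2OCCO2)/C1=C(/O[Li])COC(C)=O | intermediate (not isolated)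
22 | (Z)-enol triflate: C5=C4(OSO2CF3)(CH2OAc), triflate cis to C6=O | O=C1C(O[Si](C(C)C)(C(C)C)C(C)C)=C(C)[C@@](C)(CC/C(C)=C/CO[Si](C(C)C)(C(C)C)C(C)C)[C@@H](CCC2OCCO2)/C1=C(/OS(=O)(=O)C(F)(F)F)COC(C)=O | intermediate
23 | (E)-alkylidene enone: C5=C4(CH3)(CH2OAc), methyl cis to C6=O, dioxolane arm on C10 | O=C1C(O[Si](C(C)C)(C(C)C)C(C)C)=C(C)[C@@](C)(CC/C(C)=C/CO[Si](C(C)C)(C(C)C)C(C)C)[C@@H](CCC2OCCO2)/C1=C(/C)COC(C)=O | intermediate
24 | Stetter precursor: as 23 with a 3-oxopropyl arm on C10 | O=C1C(O[Si](C(C)C)(C(C)C)C(C)C)=C(C)[C@@](C)(CC/C(C)=C/CO[Si](C(C)C)(C(C)C)C(C)C)[C@@H](CCC=O)/C1=C(/C)COC(C)=O | intermediate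
25 | Stetter product: trans-fused decalin-3,6-dione, C4 (S) with methyl and CH2OAc, C7–OSi(i-Pr)3, C7=C8 | O=C1CC[C@H]2[C@@H](C(=O)C(O[Si](C(C)C)(C(C)C)C(C)C)=C(C)[C@@]2(C)CC/C(C)=C/CO[Si](C(C)C)(C(C)C)C(C)C)[C@@]1(C)COC(C)=O | intermediate
26 | target with both hydroxyls as triisopropylsilyl ethers (C5=C10 dienone) | CC(=O)OC[C@@]1(C)C(=O)CCC2=C1C(=O)C(O[Si](C(C)C)(C(C)C)C(C)C)=C(C)[C@@]2(C)CC/C(C)=C/CO[Si](C(C)C)(C(C)C)C(C)C | intermediate
27 | CNP0512382.1 | CC(=O)OC[C@@]1(C)C(=O)CCC2=C1C(=O)C(O)=C(C)[C@@]2(C)CC/C(C)=C/CO | target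

Total step count: 17. Longest linear sequence: 17 steps (1 → 27); 4, 7 and 19 enter as purchased materials.

Steps most likely to fail

Step 15 (Proposed new method). The Breslow intermediate may not add to the fully substituted, hindered C4; it may instead be consumed by aldehyde self-condensation or stay in the reversible addition to C6, and a mismatched catalyst face may stall turnover. The fallback closes the same bond by known radical chemistry and sets out from 24. Pinnick oxidation (NaClO2, NaH2PO4, 2-methylbut-2-ene, t-BuOH/H2O) should give the C3 carboxylic acid F1. Diphenyl diselenide and tributylphosphine convert it into the Se-phenyl selenoester F2. Bu3SnH and AIBN in benzene at 80 °C generate the C3 acyl radical, which adds 6-endo to C4 (polarity-matched addition to the enone β-carbon, giving the C6-stabilised radical at C5). Hydrogen transfer then delivers 25, where the route is rejoined. The face of attack is again fixed by the axial C10 arm.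

Step 16. The quinone may abstract hydride from the allylic C15 position of the silyl ether, or conversion may stop because the C10 hydrogen next to the quaternary C9 is hindered. The fallback sets out from 25 and masks C3 so that an enolate-type dehydrogenation becomes regiospecific. NaBH4 in MeOH/CH2Cl2 at −78 °C should reduce only the unconjugated C3 ketone to the C3 carbinol F3. Me3SiOTf/Et3N then silylates the carbinol and converts the single remaining ketone into its dienol ether, the bis(trimethylsilyl) compound F4. Saegusa–Ito oxidation with Pd(OAc)2 in MeCN and a mildly acidic work-up give the C5=C10 dienone carbinol F5. Dess–Martin periodinane reoxidises C3 and returns 26.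

Step 12. Sulfonylation may occur at the ring oxygen on C6 (loss of regiocontrol), or chelation control may be incomplete and give both enol triflate geometries. The fallback sets out from 18. Its kinetic lithium enolate (LiN(i-Pr)2, THF, −78 °C) is added to 1-acetoxypropan-2-one to give the tertiary aldol F6. Mesylation (MsCl, Et3N) and elimination with DBU give the alkylidene as an E/Z pair, from which the E isomer 23 is separated by chromatography; the Z isomer can be re-equilibrated with catalytic iodine and light. The route is rejoined at 23.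

Further compounds
F1 | step 15 | C3 carboxylic acid corresponding to aldehyde 24 | O=C1C(O[Si](C(C)C)(C(C)C)C(C)C)=C(C)[C@@](C)(CC/C(C)=C/CO[Si](C(C)C)(C(C)C)C(C)C)[C@@H](CCC(O)=O)/C1=C(/C)COC(C)=O
F2 | step 15 | Se-phenyl selenoester of F1 | O=C1C(O[Si](C(C)C)(C(C)C)C(C)C)=C(C)[C@@](C)(CC/C(C)=C/CO[Si](C(C)C)(C(C)C)C(C)C)[C@@H](CCC(=O)[Se]c2ccccc2)/C1=C(/C)COC(C)=O
F3 | step 16 | C3 carbinol from 25 (C3 epimers) | OC1CC[C@H]2[C@@H](C(=O)C(O[Si](C(C)C)(C(C)C)C(C)C)=C(C)[C@@]2(C)CC/C(C)=C/CO[Si](C(C)C)(C(C)C)C(C)C)[C@@]1(C)COC(C)=O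
F4 | step 16 | bis(trimethylsilyl) compound: C3–OSiMe3 and C5=C6–OSiMe3 dienol ether | C[Si](C)(C)OC1CC[C@H]2C(=C(O[Si](C)(C)C)C(O[Si](C(C)C)(C(C)C)C(C)C)=C(C)[C@@]2(C)CC/C(C)=C/CO[Si](C(C)C)(C(C)C)C(C)C)[C@@]1(C)COC(C)=O
F5 | step 16 | C5=C10 dienone with C3 carbinol | OC1CCC2=C(C(=O)C(O[Si](C(C)C)(C(C)C)C(C)C)=C(C)[C@@]2(C)CC/C(C)=C/CO[Si](C(C)C)(C(C)C)C(C)C)[C@@]1(C)COC(C)=O
F6 | step 12 | tertiary aldol of 18 with 1-acetoxypropan-2-one (C4 carbinol on C5) | O=C1C(O[Si](C(C)C)(C(C)C)C(C)C)=C(C)[C@@](C)(CC/C(C)=C/CO[Si](C(C)C)(C(C)C)C(C)C)[C@@H](CCC2OCCO2)C1C(C)(O)COC(C)=O
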